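**Retrosynthetic overview**
- The epimerisable bis(pyranonyl) ketone is unveiled last, by buffered oxidation of a carbinol in which only the C2/C4 relation matters (the carbinol centre is destroyed).
- The carbinol is cut at C3–C4: catalytic asymmetric vinylogous Mukaiyama aldol of the silyl trienol ether of 2,6-diethyl-3,5-dimethylpyran-4-one (ring B) with the ring-A α-pyranonyl propanal.
- The aldehyde comes from an alcohol whose stereocentre, the first of the route, is set by catalytic asymmetric silyloxymethylation of the same silyl trienol ether.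
- Ring A is ring B edited after that step (ethyl to vinyl to pentyl), because an ethyl/pentyl pyranone cannot be enolised regioselectively, whereas the symmetrical diethyl pyranone can.
- Ring order: one ring-forming step only (pentan-3-one plus propanoic acid); this pyranone is used first as ring A, then as ring B.

Assumption: the SMILES is read as drawn (R on the pentyl-pyranone side, S on the ethyl-pyranone side); the sense of induction of the IDPi catalysts cannot be predicted, so the enantiomer used in each of steps 3 and 7 is the one that gives the stated product, to be established on the first run.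

**Route**

Step 1
Reactants: 1 pentan-3-one; 2 propanoic acid
Product: 4 2,6-diethyl-3,5-dimethyl-4H-pyran-4-one, via 4,6-dimethylnonane-3,5,7-trione 3 (not isolated)
Conditions: 2 (2.5 equiv), polyphosphoric acid, 100 °C
Reagents that add atoms: none
Why: Known polyphosphoric acid cyclocondensation, in which double α-acylation of the ketone gives the 1,3,5-triketone that cyclodehydrates to the γ-pyranone; no stereocentre is formed.

Step 2
Reactants: 4
Product: 6 (Z)-triethyl[(6-ethyl-2-ethylidene-3,5-dimethyl-2H-pyran-4-yl)oxy]silane, via lithium trienolate 5 (not isolated)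
Conditions: LiN(iPr)2, THF, −78 °C; Et3SiCl, −78 to 0 °C; pentane, filtration, bulb-to-bulb distillation
Reagents that add atoms: chlorotriethylsilane, CC[Si](Cl)(CC)CC
Why: Lateral (vinylogous) deprotonation of a 2-ethyl-γ-pyranone and O-silylation of the extended enolate (silyl enol ether formation); the pyranone is symmetrical so one regioisomer forms, and the ethylidene methyl sits syn to the ring oxygen (Z) to avoid allylic strain with the 3-methyl group.

Step 3
Reactants: 6; 7 (chloromethoxy)tri(propan-2-yl)silane
Product: 8 (S)-2-ethyl-3,5-dimethyl-6-(1-{[tri(propan-2-yl)silyl]oxy}propan-2-yl)-4H-pyran-4-one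
Conditions: IDPi (BINOL-derived imidodiphosphorimidate acid, N-SO2CF3 core, 3,3'-aryl groups; 2 mol% of the enantiomer that delivers (S)-8), toluene/pentane, −78 to −60 °C; Et3N quench
Reagents that add atoms: none
Why: Proposed new method: the IDPi acid is silylated by 6 to an N-silyl Lewis acid that abstracts chloride from 7 to give the O-silylated formaldehyde oxocarbenium ion paired with the confined chiral anion; the planar Z-ethylidene carbon of 6 attacks it through one enantiotopic face inside the anion pocket (setting the S centre), aromatisation to the 4-silyloxypyrylium ion drives C–C bond formation and transfer of Et3Si to chloride closes the cycle; closest known reaction type: IDPi-catalysed Mukaiyama-type aminomethylation and aldol reactions of silyl ketene acetals with methylene iminium and oxocarbenium ions.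

Step 4
Reactants: 8
Product: 11 (S)-2-ethenyl-3,5-dimethyl-6-(1-{[tri(propan-2-yl)silyl]oxy}propan-2-yl)-4H-pyran-4-one, via lithium trienolate 9 (not isolated), via selenide 10 (not isolated)
Conditions: LiN(iPr)2, THF, −78 °C; PhSeBr; then H2O2 (30% aq.), pyridine, CH2Cl2, 0 °C to rt
Reagents that add atoms: none
Why: α-Selenenylation of the vinylogous enolate and selenoxide syn-elimination (the only β-hydrogens are on the methyl group) turn the remaining ethyl group into vinyl; the amide base takes the unhindered CH2 proton and not the tertiary C–H of the stereocentre, which stays S.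

Step 5
Reactants: 11; 12 propylmagnesium chloride
Product: 15 (S)-2-(1-hydroxypropan-2-yl)-3,5-dimethyl-6-pentyl-4H-pyran-4-one, via trimethylsilyl trienol ether 13 (not isolated), via silyl-protected pentylpyranone 14 (not isolated)
Conditions: 12 (1.5 equiv), CuBr·SMe2 (10 mol%), Me3SiCl, THF, −78 °C; then Bu4NF, THF, 0 °C to rt
Reagents that add atoms: none
Why: Copper-catalysed 1,6-conjugate addition of the Grignard reagent to the vinyl pyranone (the ring β-carbons are tetrasubstituted, so the terminal CH2 is the only open acceptor site) builds the pentyl chain, and fluoride then removes both silyl groups; the stereocentre is not involved.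

Step 6
Reactants: 15
Product: 16 (R)-2-(3,5-dimethyl-4-oxo-6-pentyl-4H-pyran-2-yl)propanal
Conditions: Dess–Martin periodinane, NaHCO3, CH2Cl2, 0 °C; cold Na2S2O3/NaHCO3 wash, dried, used at once
Reagents that add atoms: none
Why: Dess–Martin oxidation under buffered, base-free conditions keeps the configuration (the descriptor changes from S to R only because CHO outranks the ring carbon); the enolisable aldehyde is neither stored nor chromatographed.

Step 7
Reactants: 16; 6
Product: 18 (2S,3R,4R)-2-(3,5-dimethyl-4-oxo-6-pentyl-4H-pyran-2-yl)-4-(6-ethyl-3,5-dimethyl-4-oxo-4H-pyran-2-yl)pentan-3-ol, via triethylsilyl ether 17 (not isolated)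
Conditions: 6 (1.5 equiv), the matched enantiomer of IDPi (5 mol%), toluene, −78 °C, 16 added last; then 1 M HCl, THF, 0 °C
Reagents that add atoms: none
Why: Proposed new method: the N-silylated IDPi converts the aldehyde into a silyloxocarbenium ion held in the chiral anion pocket and the exocyclic carbon of 6 adds through an open antiperiplanar transition state, driven by formation of the aromatic 4-silyloxypyrylium ion, which passes Et3Si on to the aldolate; the catalyst exposes the Felkin–Anh face of 16 (matched case, C3 oxygen syn to the C2 methyl) and the open transition state places the new C4 methyl syn to that oxygen, giving the all-syn triad with the C2 and C4 methyl groups in the required pseudo-meso relation; closest known reaction type: disulfonimide- and IDPi-catalysed vinylogous Mukaiyama aldol reactions of silyl dienol ethers with aldehydes.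

Step 8
Reactants: 18
Product: 19 (2R,4S)-2-(3,5-dimethyl-4-oxo-6-pentyl-4H-pyran-2-yl)-4-(6-ethyl-3,5-dimethyl-4-oxo-4H-pyran-2-yl)pentan-3-one
Conditions: Dess–Martin periodinane, NaHCO3, CH2Cl2, 0 °C to rt; rapid filtration through deactivated silica, stored cold
Reagents that add atoms: none
Why: Dess–Martin oxidation of the hindered secondary alcohol under buffered conditions gives the ketone without enolising the two flanking centres, whose spatial arrangement is unchanged (C2 and C4 become R and S through the change in substituent ranking); the C3 epimer of 18 would give the same ketone.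

**Compound list**
1 | pentan-3-one | CCC(=O)CC | starting material
2 | propanoic acid | CCC(=O)O | starting material
3 | 4,6-dimethylnonane-3,5,7-trione (stereoisomer mixture) | CCC(=O)C(C)C(=O)C(C)C(=O)CC | intermediate
4 | 2,6-diethyl-3,5-dimethyl-4H-pyran-4-one | CCc1oc(CC)c(C)c(=O)c1C | intermediate
5 | lithium (Z)-6-ethyl-2-ethylidene-3,5-dimethyl-2H-pyran-4-olate | C/C=C1\OC(CC)=C(C)C([O-])=C1C.[Li+] | intermediate
6 | (Z)-triethyl[(6-ethyl-2-ethylidene-3,5-dimethyl-2H-pyran-4-yl)oxy]silane | C/C=C1\OC(CC)=C(C)C(O[Si](CC)(CC)CC)=C1C | intermediate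
7 | (chloromethoxy)tri(propan-2-yl)silane | CC(C)[Si](OCCl)(C(C)C)C(C)C | starting material
8 | (S)-2-ethyl-3,5-dimethyl-6-(1-{[tri(propan-2-yl)silyl]oxy}propan-2-yl)-4H-pyran-4-one | CCc1oc([C@@H](C)CO[Si](C(C)C)(C(C)C)C(C)C)c(C)c(=O)c1C | intermediate
9 | lithium (Z)-2-ethylidene-3,5-dimethyl-6-[(2S)-1-{[tri(propan-2-yl)silyl]oxy}propan-2-yl]-2H-pyran-4-olate | C/C=C1\OC([C@@H](C)CO[Si](C(C)C)(C(C)C)C(C)C)=C(C)C([O-])=C1C.[Li+] | intermediate
10 | 3,5-dimethyl-2-[1-(phenylselanyl)ethyl]-6-[(2S)-1-{[tri(propan-2-yl)silyl]oxy}propan-2-yl]-4H-pyran-4-one (both epimers at the selenium-bearing carbon) | CC([Se]c1ccccc1)c1oc([C@@H](C)CO[Si](C(C)C)(C(C)C)C(C)C)c(C)c(=O)c1C | intermediate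
11 | (S)-2-ethenyl-3,5-dimethyl-6-(1-{[tri(propan-2-yl)silyl]oxy}propan-2-yl)-4H-pyran-4-one | C=Cc1oc([C@@H](C)CO[Si](C(C)C)(C(C)C)C(C)C)c(C)c(=O)c1C | intermediate
12 | propylmagnesium chloride | CCC[Mg]Cl | starting material
13 | {(2S)-2-[(6Z)-3,5-dimethyl-6-pentylidene-4-(trimethylsilyloxy)-6H-pyran-2-yl]propoxy}tri(propan-2-yl)silane | CCCC/C=C1\OC([C@@H](C)CO[Si](C(C)C)(C(C)C)C(C)C)=C(C)C(O[Si](C)(C)C)=C1C | intermediate
14 | (S)-3,5-dimethyl-2-pentyl-6-(1-{[tri(propan-2-yl)silyl]oxy}propan-2-yl)-4H-pyran-4-one | CCCCCc1oc([C@@H](C)CO[Si](C(C)C)(C(C)C)C(C)C)c(C)c(=O)c1C | intermediate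
15 | (S)-2-(1-hydroxypropan-2-yl)-3,5-dimethyl-6-pentyl-4H-pyran-4-one | CCCCCc1oc([C@@H](C)CO)c(C)c(=O)c1C | intermediate
16 | (R)-2-(3,5-dimethyl-4-oxo-6-pentyl-4H-pyran-2-yl)propanal | CCCCCc1oc([C@@H](C)C=O)c(C)c(=O)c1C | intermediate
17 | (2S,3R,4R)-2-(3,5-dimethyl-4-oxo-6-pentyl-4H-pyran-2-yl)-4-(6-ethyl-3,5-dimethyl-4-oxo-4H-pyran-2-yl)-3-(triethylsilyloxy)pentane | CCCCCc1oc([C@@H](C)[C@H](O[Si](CC)(CC)CC)[C@@H](C)c2oc(CC)c(C)c(=O)c2C)c(C)c(=O)c1C | intermediate
18 | (2S,3R,4R)-2-(3,5-dimethyl-4-oxo-6-pentyl-4H-pyran-2-yl)-4-(6-ethyl-3,5-dimethyl-4-oxo-4H-pyran-2-yl)pentan-3-ol (all-syn) | CCCCCc1oc([C@@H](C)[C@H](O)[C@@H](C)c2oc(CC)c(C)c(=O)c2C)c(C)c(=O)c1C | intermediate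
19 | (2R,4S)-2-(3,5-dimethyl-4-oxo-6-pentyl-4H-pyran-2-yl)-4-(6-ethyl-3,5-dimethyl-4-oxo-4H-pyran-2-yl)pentan-3-one | CCCCCc1oc([C@@H](C)C(=O)[C@@H](C)c2oc(CC)c(C)c(=O)c2C)c(C)c(=O)c1C | target

**Step count**
Total steps: 8. Longest linear sequence: 8 (steps 1 to 8; compound 6 from step 2 is used in step 3 and again in step 7).

**Steps most likely to fail**

Step 3 (proposed new method). The pyranone carbonyl is a strong silyl acceptor, so the catalyst may rest as a silyloxypyrylium ion pair and turn over slowly. The catalyst must also tell H from CH3 on the nucleophile, and a silylated molecule of 8 could lose its α-proton and racemise. Fallback with known chemistry, setting out from 4 and returning at 8: lithium trienolate 5 (from 4 and LiN(iPr)2) is C-formylated with ethyl formate to give racemic 2-(6-ethyl-3,5-dimethyl-4-oxo-4H-pyran-2-yl)propanal F1, which enolises readily. A ketoreductase with NADP+/propan-2-ol recycling in pH 7 phosphate buffer then reduces it under dynamic kinetic resolution, as established for racemic 2-arylpropanals, to (S)-2-ethyl-6-(1-hydroxypropan-2-yl)-3,5-dimethyl-4H-pyran-4-one F2. Silylation of F2 with iPr3SiCl and imidazole in DMF gives 8.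

Step 7 (proposed new method). The two pyranone carbonyls can capture the silylium catalyst, and silylation of ring A makes the aldehyde α-proton more acidic, so 16 may racemise. The syn/anti preference of the trienol ether is also unknown: the all-syn and anti,anti carbinols both lead to 19, but a 3,4-anti product from Felkin attack leads to the (2R,4R) ketone. Fallback with known chemistry, setting out from 16 and 4 and returning at 18: preformed lithium trienolate 5 is added to 16 in THF at −100 to −78 °C, the established stoichiometric aldol of lithiated 2-ethyl-γ-pyranones. Felkin control fixes C3 but C4 forms with little selectivity, so 18 is separated by preparative HPLC from its C4 epimer, the (2S,3R,4S)-carbinol F4, and carried into step 8.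

Step 5. The Grignard reagent may add 1,2 to the pyranone carbonyl, or the vinyl pyranone may oligomerise through its own trienolate. Fallback, setting out from 11 and returning at 14: cross-metathesis of 11 with pent-1-ene (second-generation Grubbs catalyst RuCl2(=CHPh)(H2IMes)(PCy3), CH2Cl2, 40 °C) gives (S,E)-3,5-dimethyl-2-(pent-1-en-1-yl)-6-(1-{[tri(propan-2-yl)silyl]oxy}propan-2-yl)-4H-pyran-4-one F3. Hydrogenation (H2, Pd/C, EtOAc) gives 14, isolated this time, which is desilylated with Bu4NF as in step 5 to give 15.

**Further compounds**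
F1 | step 3 | 2-(6-ethyl-3,5-dimethyl-4-oxo-4H-pyran-2-yl)propanal (racemic) | CCc1oc(C(C)C=O)c(C)c(=O)c1C
F2 | step 3 | (S)-2-ethyl-6-(1-hydroxypropan-2-yl)-3,5-dimethyl-4H-pyran-4-one | CCc1oc([C@@H](C)CO)c(C)c(=O)c1C
F3 | step 5 | (S,E)-3,5-dimethyl-2-(pent-1-en-1-yl)-6-(1-{[tri(propan-2-yl)silyl]oxy}propan-2-yl)-4H-pyran-4-one | CCC/C=C/c1oc([C@@H](C)CO[Si](C(C)C)(C(C)C)C(C)C)c(C)c(=O)c1C
F4 | step 7 | (2S,3R,4S)-2-(3,5-dimethyl-4-oxo-6-pentyl-4H-pyran-2-yl)-4-(6-ethyl-3,5-dimethyl-4-oxo-4H-pyran-2-yl)pentan-3-ol | CCCCCc1oc([C@@H](C)[C@H](O)[C@H](C)c2oc(CC)c(C)c(=O)c2C)c(C)c(=O)c1C
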